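**Retrosynthetic overview**

- The strategy rests on the C7–C8–C9 unit. C7 with ring A is the carbinol of a mandelic acid and C8 is its carboxyl carbon, so the C8–O4′ ether to ring B can be made as an aryl ester. C9 is then added as a methylene and oxidised through a silicon tether on O7.
- Target 20 ⇒ diol 18 (benzyl and acetonide removed last) ⇒ C9–OH from C9–Si by Tamao oxidation of oxasilolane 17.
- 17 ⇒ C9–Si and C8–H by intramolecular hydrosilylation of the O7–SiHMe2 enol ether 16 ⇒ C8=C9 by methylenation of aryl ester 13.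
- 13 ⇒ mandelic acid 7 (C7 from asymmetric transfer hydrogenation of a glyoxylate) and phenol 12. Both come from aryl bromide 2: its aryllithium is acylated by dimethyl oxalate and its Grignard reagent opens (S)-benzyl glycidyl ether.
- Rings: both benzene rings are bought. The dioxolane (step 8) and then the 1-oxa-2-silacyclopentane (step 13) are formed in that order and both are opened again before the end.

Key step: step 13

Remark on labels: C7, C8 and C9 are carbons 1, 2 and 3 of the propane-1,3-diol chain (C7 benzylic, on ring A); O4′ is the phenolic oxygen of ring B.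

Remark on the chemistry: the facial sense of step 3 is assigned from the aryl alkyl ketone model; the C7 configuration of 5 is to be checked through its MTPA esters before going on, and the antipodal ligand would be used if the check required it.

**Route**

Step 1
Reactants: 1 4-bromo-2,6-dimethoxyphenol
Product: 2 2-(benzyloxy)-5-bromo-1,3-dimethoxybenzene
Conditions: BnBr, K2CO3, DMF, 60 °C
Reagents that add atoms: benzyl bromide, BrCc1ccccc1
Why: Williamson ether synthesis, in which the phenoxide formed by K2CO3 displaces bromide from the benzylic halide.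

Step 2
Reactants: 2 2-(benzyloxy)-5-bromo-1,3-dimethoxybenzene
Product: 4 methyl [4-(benzyloxy)-3,5-dimethoxyphenyl](oxo)acetate, via aryllithium 3 (not isolated)
Conditions: n-BuLi (1.05 equiv), THF, −78 °C; then transferred by cannula into (CO2Me)2 (2 equiv), THF, −78 °C; aq. NH4Cl
Reagents that add atoms: dimethyl oxalate, COC(=O)C(=O)OC; n-butyllithium, [Li]CCCC (its lithium is held only in intermediate 3)
Why: Bromine–lithium exchange followed by acylation of the aryllithium by a dialkyl oxalate, where inverse addition at −78 °C keeps the lithium hemiketal alkoxide intact until the quench so that only one addition should occur.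

Step 3
Reactants: 4 methyl [4-(benzyloxy)-3,5-dimethoxyphenyl](oxo)acetate
Product: 5 methyl (2S)-[4-(benzyloxy)-3,5-dimethoxyphenyl](hydroxy)acetate
Conditions: RuCl[(R,R)-TsDPEN](p-cymene) (1 mol%), HCO2H/Et3N (5:2), CH2Cl2, 25 °C
Reagents that add atoms: none
Why: Asymmetric transfer hydrogenation of an activated aryl ketone through the Ru–H/N–H bifunctional transition state, in which ring A is expected to lie under the η6-cymene so that the (R,R)-ligand delivers hydride to the face that gives the (S)-carbinol at C7.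

Step 4
Reactants: 5 methyl (2S)-[4-(benzyloxy)-3,5-dimethoxyphenyl](hydroxy)acetate
Product: 6 methyl (2S)-[4-(benzyloxy)-3,5-dimethoxyphenyl][(tert-butyldimethylsilyl)oxy]acetate
Conditions: TBSCl, imidazole, DMF, 25 °C
Reagents that add atoms: tert-butyldimethylsilyl chloride, CC(C)(C)[Si](C)(C)Cl
Why: Imidazole-promoted silylation of a secondary alcohol, which leaves the C7 stereocentre untouched.

Step 5
Reactants: 6 methyl (2S)-[4-(benzyloxy)-3,5-dimethoxyphenyl][(tert-butyldimethylsilyl)oxy]acetate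
Product: 7 (2S)-[4-(benzyloxy)-3,5-dimethoxyphenyl][(tert-butyldimethylsilyl)oxy]acetic acid
Conditions: LiOH·H2O, THF/H2O (3:1), 0 °C; then 1 M HCl to pH 4, 0 °C
Reagents that add atoms: lithium hydroxide, [Li+].[OH-]
Why: Saponification of a methyl ester, in which hydroxide attack on the carbonyl at 0 °C should outrun α-deprotonation and the carboxylate formed is no longer enolisable, so C7 and the silyl ether are kept.

Step 6
Reactants: 2 2-(benzyloxy)-5-bromo-1,3-dimethoxybenzene; 8 (S)-benzyl glycidyl ether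
Product: 10 (2S)-1-(benzyloxy)-3-[4-(benzyloxy)-3,5-dimethoxyphenyl]propan-2-ol, via arylmagnesium bromide 9 (not isolated)
Conditions: Mg turnings, THF, 50 °C; then CuI (10 mol%), 8, THF, −30 → 0 °C; aq. NH4Cl
Reagents that add atoms: magnesium, [Mg] (held only in intermediate 9)
Why: Copper-catalysed Grignard opening of a terminal epoxide by SN2 attack at the unsubstituted carbon, so the stereocentre of 8 is not touched and becomes the (S)-carbinol of the ring B side chain.

Step 7
Reactants: 10 (2S)-1-(benzyloxy)-3-[4-(benzyloxy)-3,5-dimethoxyphenyl]propan-2-ol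
Product: 11 4-[(2S)-2,3-dihydroxypropyl]-2,6-dimethoxyphenol
Conditions: H2 (1 atm), 10% Pd/C, MeOH, 25 °C
Reagents that add atoms: none
Why: Hydrogenolysis of the aryl and the alkyl benzyl ether over palladium, with no other reducible group present.

Step 8
Reactants: 11 4-[(2S)-2,3-dihydroxypropyl]-2,6-dimethoxyphenol
Product: 12 4-{[(4S)-2,2-dimethyl-1,3-dioxolan-4-yl]methyl}-2,6-dimethoxyphenol
Conditions: Me2C(OMe)2, PPTS (5 mol%), acetone, 25 °C; Et3N quench
Reagents that add atoms: 2,2-dimethoxypropane, COC(C)(C)OC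
Why: Acid-catalysed transketalisation, in which the 1,2-diol closes the five-membered dioxolane while the phenol forms no stable mixed ketal and stays free.

Step 9
Reactants: 7 (2S)-[4-(benzyloxy)-3,5-dimethoxyphenyl][(tert-butyldimethylsilyl)oxy]acetic acid; 12 4-{[(4S)-2,2-dimethyl-1,3-dioxolan-4-yl]methyl}-2,6-dimethoxyphenol
Product: 13 4-{[(4S)-2,2-dimethyl-1,3-dioxolan-4-yl]methyl}-2,6-dimethoxyphenyl (2S)-[4-(benzyloxy)-3,5-dimethoxyphenyl][(tert-butyldimethylsilyl)oxy]acetate
Conditions: EDC·HCl, DMAP (10 mol%), CH2Cl2, 0 → 25 °C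
Reagents that add atoms: none
Why: Steglich esterification, in which the acylpyridinium ion is captured by the phenol and the low temperature and substoichiometric DMAP should hold back the ketene and enol pathways that would erode C7.

Step 10
Reactants: 13 4-{[(4S)-2,2-dimethyl-1,3-dioxolan-4-yl]methyl}-2,6-dimethoxyphenyl (2S)-[4-(benzyloxy)-3,5-dimethoxyphenyl][(tert-butyldimethylsilyl)oxy]acetate
Product: 14 tert-butyl{[(1S)-1-[4-(benzyloxy)-3,5-dimethoxyphenyl]-2-(4-{[(4S)-2,2-dimethyl-1,3-dioxolan-4-yl]methyl}-2,6-dimethoxyphenoxy)prop-2-en-1-yl]oxy}dimethylsilane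
Conditions: Cp2TiMe2 (3 equiv), toluene, 65 °C, dark; then hexane, filtration through basic alumina
Reagents that add atoms: Cp2TiMe2 (dimethyltitanocene), C[Ti+2]C.c1cc[cH-]c1.c1cc[cH-]c1
Why: Petasis methylenation, in which thermally formed Cp2Ti=CH2 adds [2+2] to the electrophilic aryl ester carbonyl and cycloreverts to the C8=C9 enol ether under non-basic conditions that leave C7 alone.

Step 11
Reactants: 14 tert-butyl{[(1S)-1-[4-(benzyloxy)-3,5-dimethoxyphenyl]-2-(4-{[(4S)-2,2-dimethyl-1,3-dioxolan-4-yl]methyl}-2,6-dimethoxyphenoxy)prop-2-en-1-yl]oxy}dimethylsilane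
Product: 15 (1S)-1-[4-(benzyloxy)-3,5-dimethoxyphenyl]-2-(4-{[(4S)-2,2-dimethyl-1,3-dioxolan-4-yl]methyl}-2,6-dimethoxyphenoxy)prop-2-en-1-ol
Conditions: Bu4NF, THF, 0 → 25 °C; chromatography on Et3N-treated silica
Reagents that add atoms: none
Why: Fluoride desilylation, which keeps the medium basic so that the acid-labile aryl enol ether and the acetonide should survive.

Step 12
Reactants: 15 (1S)-1-[4-(benzyloxy)-3,5-dimethoxyphenyl]-2-(4-{[(4S)-2,2-dimethyl-1,3-dioxolan-4-yl]methyl}-2,6-dimethoxyphenoxy)prop-2-en-1-ol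
Product: 16 {[(1S)-1-[4-(benzyloxy)-3,5-dimethoxyphenyl]-2-(4-{[(4S)-2,2-dimethyl-1,3-dioxolan-4-yl]methyl}-2,6-dimethoxyphenoxy)prop-2-en-1-yl]oxy}dimethylsilane
Conditions: (HMe2Si)2NH (1.5 equiv), hexane, 25 → 50 °C; volatiles removed in vacuo, used crude
Reagents that add atoms: 1,1,3,3-tetramethyldisilazane, C[SiH](C)N[SiH](C)C
Why: Silylation of the alcohol by a disilazane with loss of ammonia, which generates no acid or halide and installs the Si–H tether on O7.

Step 13
Reactants: 16 {[(1S)-1-[4-(benzyloxy)-3,5-dimethoxyphenyl]-2-(4-{[(4S)-2,2-dimethyl-1,3-dioxolan-4-yl]methyl}-2,6-dimethoxyphenoxy)prop-2-en-1-yl]oxy}dimethylsilane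
Product: 17 (4R,5S)-5-[4-(benzyloxy)-3,5-dimethoxyphenyl]-4-(4-{[(4S)-2,2-dimethyl-1,3-dioxolan-4-yl]methyl}-2,6-dimethoxyphenoxy)-2,2-dimethyl-1,2-oxasilolane (4,5-cis)
Conditions: Pt2[(CH2=CHSiMe2)2O]3 (0.5 mol% zerovalent platinum), hexane, 25 → 50 °C
Reagents that add atoms: none
Why: Si–H adds oxidatively to zerovalent platinum, the tethered C8=C9 enol ether inserts into Pt–H so that hydrogen goes to C8 and platinum to C9 within a six-membered platinacycle, and C9–Si reductive elimination releases the ring (Chalk–Harrod cycle). The closest known reaction type is the platinum-catalysed intramolecular hydrosilylation of dimethylsilyl ethers of α-hydroxy enol ethers, which is established to give 2,3-syn products. The 1-oxa-2-silacyclopentane closes in the 5-endo mode with respect to the alkene, because the only alternative for an allylic silyl ether, 4-exo closure to an oxasiletane, is too strained and would put silicon on the oxygen-bearing carbon. C8 is set by C7: A(1,2) strain between ring A and the C8 aryloxy group keeps C7–H near the enol ether plane, the O7–Si link holds Pt–H on the face that carries O7, and hydrogen therefore reaches C8 anti to ring A, which places aryl and aryloxy cis on the ring, that is 7,8-syn (threo). The step needs regioselectivity, which the short tether and the unsubstituted C9 terminus secure, facial selectivity, which the C7 stereocentre secures, and chemoselectivity against β-aryloxy loss from the C9–platinum intermediate and against alkene migration to C7=C8, which fast ring-closing reductive elimination at 25–50 °C should secure.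

Step 14
Reactants: 17 (4R,5S)-5-[4-(benzyloxy)-3,5-dimethoxyphenyl]-4-(4-{[(4S)-2,2-dimethyl-1,3-dioxolan-4-yl]methyl}-2,6-dimethoxyphenoxy)-2,2-dimethyl-1,2-oxasilolane
Product: 18 (1S,2S)-1-[4-(benzyloxy)-3,5-dimethoxyphenyl]-2-(4-{[(4S)-2,2-dimethyl-1,3-dioxolan-4-yl]methyl}-2,6-dimethoxyphenoxy)propane-1,3-diol
Conditions: 30% H2O2, KF, KHCO3, THF/MeOH (1:1), 25 → 40 °C; aq. Na2S2O3
Reagents that add atoms: hydrogen peroxide, OO
Why: Tamao oxidation, in which hydroperoxide adds to the fluoride-activated alkoxysilane and C9 shifts from silicon to oxygen, giving C9–OH and freeing O7 without touching C8.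

Step 15
Reactants: 18 (1S,2S)-1-[4-(benzyloxy)-3,5-dimethoxyphenyl]-2-(4-{[(4S)-2,2-dimethyl-1,3-dioxolan-4-yl]methyl}-2,6-dimethoxyphenoxy)propane-1,3-diol
Product: 19 (1S,2S)-1-[4-(benzyloxy)-3,5-dimethoxyphenyl]-2-{4-[(2S)-2,3-dihydroxypropyl]-2,6-dimethoxyphenoxy}propane-1,3-diol
Conditions: AcOH/H2O/THF (3:1:1), 35 °C
Reagents that add atoms: none
Why: Acid-catalysed hydrolysis of the terminal isopropylidene ketal, run while the ring A phenol is still benzylated so that the C7 carbinol cannot ionise through a quinone methide and epimerise.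

Step 16
Reactants: 19 (1S,2S)-1-[4-(benzyloxy)-3,5-dimethoxyphenyl]-2-{4-[(2S)-2,3-dihydroxypropyl]-2,6-dimethoxyphenoxy}propane-1,3-diol
Product: 20 (1S,2S)-2-{4-[(2S)-2,3-dihydroxypropyl]-2,6-dimethoxyphenoxy}-1-(4-hydroxy-3,5-dimethoxyphenyl)propane-1,3-diol
Conditions: H2 (1 atm), 10% Pd/C, EtOAc/EtOH, 25 °C, stopped when 19 is consumed
Reagents that add atoms: none
Why: Hydrogenolysis of the aryl benzyl ether under neutral conditions, where this ether should cleave much faster than the secondary C7–OH and C8–O4′ benzylic bonds.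

**Compound list**

1 | 4-bromo-2,6-dimethoxyphenol | COc1cc(Br)cc(OC)c1O | starting material
2 | 2-(benzyloxy)-5-bromo-1,3-dimethoxybenzene | COc1cc(Br)cc(OC)c1OCc1ccccc1 | intermediate
3 | [4-(benzyloxy)-3,5-dimethoxyphenyl]lithium | COc1cc([Li])cc(OC)c1OCc1ccccc1 | intermediate (not isolated)
4 | methyl [4-(benzyloxy)-3,5-dimethoxyphenyl](oxo)acetate | COC(=O)C(=O)c1cc(OC)c(OCc2ccccc2)c(OC)c1 | intermediate
5 | methyl (2S)-[4-(benzyloxy)-3,5-dimethoxyphenyl](hydroxy)acetate | COC(=O)[C@@H](O)c1cc(OC)c(OCc2ccccc2)c(OC)c1 | intermediate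
6 | methyl (2S)-[4-(benzyloxy)-3,5-dimethoxyphenyl][(tert-butyldimethylsilyl)oxy]acetate | COC(=O)[C@@H](O[Si](C)(C)C(C)(C)C)c1cc(OC)c(OCc2ccccc2)c(OC)c1 | intermediate
7 | (2S)-[4-(benzyloxy)-3,5-dimethoxyphenyl][(tert-butyldimethylsilyl)oxy]acetic acid | OC(=O)[C@@H](O[Si](C)(C)C(C)(C)C)c1cc(OC)c(OCc2ccccc2)c(OC)c1 | intermediate
8 | (S)-benzyl glycidyl ether, (2S)-2-[(benzyloxy)methyl]oxirane | C1[C@H](O1)COCc2ccccc2 | starting material
9 | [4-(benzyloxy)-3,5-dimethoxyphenyl]magnesium bromide | COc1cc([Mg]Br)cc(OC)c1OCc1ccccc1 | intermediate (not isolated)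
10 | (2S)-1-(benzyloxy)-3-[4-(benzyloxy)-3,5-dimethoxyphenyl]propan-2-ol | COc1cc(C[C@H](O)COCc2ccccc2)cc(OC)c1OCc1ccccc1 | intermediate
11 | 4-[(2S)-2,3-dihydroxypropyl]-2,6-dimethoxyphenol | COc1cc(C[C@H](O)CO)cc(OC)c1O | intermediate
12 | 4-{[(4S)-2,2-dimethyl-1,3-dioxolan-4-yl]methyl}-2,6-dimethoxyphenol | COc1cc(C[C@H]2COC(C)(C)O2)cc(OC)c1O | intermediate
13 | 4-{[(4S)-2,2-dimethyl-1,3-dioxolan-4-yl]methyl}-2,6-dimethoxyphenyl (2S)-[4-(benzyloxy)-3,5-dimethoxyphenyl][(tert-butyldimethylsilyl)oxy]acetate | COc1cc(C[C@H]2COC(C)(C)O2)cc(OC)c1OC(=O)[C@@H](O[Si](C)(C)C(C)(C)C)c1cc(OC)c(OCc2ccccc2)c(OC)c1 | intermediate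
14 | tert-butyl{[(1S)-1-[4-(benzyloxy)-3,5-dimethoxyphenyl]-2-(4-{[(4S)-2,2-dimethyl-1,3-dioxolan-4-yl]methyl}-2,6-dimethoxyphenoxy)prop-2-en-1-yl]oxy}dimethylsilane | COc1cc([C@H](O[Si](C)(C)C(C)(C)C)C(=C)Oc2c(OC)cc(C[C@H]3COC(C)(C)O3)cc2OC)cc(OC)c1OCc1ccccc1 | intermediate
15 | (1S)-1-[4-(benzyloxy)-3,5-dimethoxyphenyl]-2-(4-{[(4S)-2,2-dimethyl-1,3-dioxolan-4-yl]methyl}-2,6-dimethoxyphenoxy)prop-2-en-1-ol | COc1cc([C@H](O)C(=C)Oc2c(OC)cc(C[C@H]3COC(C)(C)O3)cc2OC)cc(OC)c1OCc1ccccc1 | intermediate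
16 | {[(1S)-1-[4-(benzyloxy)-3,5-dimethoxyphenyl]-2-(4-{[(4S)-2,2-dimethyl-1,3-dioxolan-4-yl]methyl}-2,6-dimethoxyphenoxy)prop-2-en-1-yl]oxy}dimethylsilane | COc1cc([C@H](O[SiH](C)C)C(=C)Oc2c(OC)cc(C[C@H]3COC(C)(C)O3)cc2OC)cc(OC)c1OCc1ccccc1 | intermediate (key-step precursor)
17 | (4R,5S)-5-[4-(benzyloxy)-3,5-dimethoxyphenyl]-4-(4-{[(4S)-2,2-dimethyl-1,3-dioxolan-4-yl]methyl}-2,6-dimethoxyphenoxy)-2,2-dimethyl-1,2-oxasilolane | COc1cc([C@@H]2O[Si](C)(C)C[C@@H]2Oc2c(OC)cc(C[C@H]3COC(C)(C)O3)cc2OC)cc(OC)c1OCc1ccccc1 | intermediate (key-step product)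
18 | (1S,2S)-1-[4-(benzyloxy)-3,5-dimethoxyphenyl]-2-(4-{[(4S)-2,2-dimethyl-1,3-dioxolan-4-yl]methyl}-2,6-dimethoxyphenoxy)propane-1,3-diol | COc1cc([C@H](O)[C@H](CO)Oc2c(OC)cc(C[C@H]3COC(C)(C)O3)cc2OC)cc(OC)c1OCc1ccccc1 | intermediate
19 | (1S,2S)-1-[4-(benzyloxy)-3,5-dimethoxyphenyl]-2-{4-[(2S)-2,3-dihydroxypropyl]-2,6-dimethoxyphenoxy}propane-1,3-diol | COc1cc([C@H](O)[C@H](CO)Oc2c(OC)cc(C[C@H](O)CO)cc2OC)cc(OC)c1OCc1ccccc1 | intermediate
20 | (1S,2S)-2-{4-[(2S)-2,3-dihydroxypropyl]-2,6-dimethoxyphenoxy}-1-(4-hydroxy-3,5-dimethoxyphenyl)propane-1,3-diol | COc1cc([C@H](O)[C@H](CO)Oc2c(OC)cc(C[C@H](O)CO)cc2OC)cc(OC)c1O | target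

**Totals**

Total step count: 16.
Longest linear sequence: 13 steps (steps 1–5 and 9–16); the ring B branch (steps 1, 6–8) joins at step 9.

**Steps most likely to fail**

Step 13. Hydrogen delivery to C8 may lose facial selectivity because the C8 substituent is a bulky aryloxy group, or the C9–platinum intermediate may expel aryloxide before the C9–Si bond forms. The fallback sets out from phenol 12 and comes back at diol 18. It gives up the relay from C7 and sets C7 and C8 together under auxiliary control. Phenol 12 would be O-alkylated with bromoacetic acid (NaH, THF) to {4-[(4S)-(2,2-dimethyl-1,3-dioxolan-4-yl)methyl]-2,6-dimethoxyphenoxy}acetic acid F1. Its mixed pivalic anhydride (t-BuCOCl, Et3N) would acylate lithiated (R)-4-benzyl-1,3-oxazolidin-2-one (n-BuLi, THF, −78 °C) to the aryloxyacetyl imide F2. An Evans syn glycolate aldol (Bu2BOTf, i-Pr2NEt, CH2Cl2, −78 °C) with purchased 4-(benzyloxy)-3,5-dimethoxybenzaldehyde should give the (2R,3S)-aldol adduct F3, which has the target's 7,8-threo arrangement. LiBH4 in THF/H2O would then cleave the auxiliary reductively and give 18, and steps 15 and 16 follow unchanged.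

Step 10. The titanium methylidene may fail to add to a carbonyl crowded by the 2,6-dimethoxyaryl ester oxygen and the fully substituted C7, or the ester may lose phenoxide instead. The fallback sets out from methyl ester 6 and comes back at enol ether 14, so the key step is kept; the C8–O4′ bond is made by cross-coupling in place of esterification and methylenation. Ester 6 would be converted (MeNH(OMe)·HCl, i-PrMgCl, THF, −20 °C) into the Weinreb amide F4, and MeMgBr would give the methyl ketone F5. Kinetic deprotonation on the methyl side (KN(SiMe3)2, PhNTf2, THF, −78 °C; C7–H is shielded by the silyloxy group and ring A) should give the enol triflate F6. Palladium-catalysed C–O coupling of F6 with phenol 12 (Pd2(dba)3, 2-(di-tert-butylphosphino)biphenyl, K3PO4, toluene, 80 °C) would then give 14.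

Step 9. Activation of the α-aryl acid may partly racemise C7 through ketene or enol forms of the acylpyridinium ion, and acylation of the hindered phenol may be slow enough to favour this. The fallback sets out from keto ester 4 and comes back at ester 13; it forms the aryl ester before C7 is stereogenic. Keto ester 4 would be saponified (LiOH, THF/H2O, 0 °C) to [4-(benzyloxy)-3,5-dimethoxyphenyl](oxo)acetic acid F7. Coupling with phenol 12 (EDC·HCl, DMAP, CH2Cl2) would give the aryl arylglyoxylate F8. Transfer hydrogenation with RuCl[(R,R)-TsDPEN](p-cymene) in HCO2H/Et3N and CH2Cl2 at 0 °C would then set C7 on the finished ester and give the hydroxy ester F9. Silylation (TBSCl, imidazole, DMF) would return to 13.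

**Further compounds**

F1 | step 13 | {4-[(4S)-(2,2-dimethyl-1,3-dioxolan-4-yl)methyl]-2,6-dimethoxyphenoxy}acetic acid | COc1cc(C[C@H]2COC(C)(C)O2)cc(OC)c1OCC(=O)O
F2 | step 13 | (4R)-4-benzyl-3-[(4-{[(4S)-2,2-dimethyl-1,3-dioxolan-4-yl]methyl}-2,6-dimethoxyphenoxy)acetyl]-1,3-oxazolidin-2-one | COc1cc(C[C@H]2COC(C)(C)O2)cc(OC)c1OCC(=O)N1[C@H](Cc2ccccc2)COC1=O
F3 | step 13 | (4R)-4-benzyl-3-[(2R,3S)-3-[4-(benzyloxy)-3,5-dimethoxyphenyl]-2-(4-{[(4S)-2,2-dimethyl-1,3-dioxolan-4-yl]methyl}-2,6-dimethoxyphenoxy)-3-hydroxypropanoyl]-1,3-oxazolidin-2-one | COc1cc([C@H](O)[C@H](C(=O)N2[C@H](Cc3ccccc3)COC2=O)Oc2c(OC)cc(C[C@H]3COC(C)(C)O3)cc2OC)cc(OC)c1OCc1ccccc1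
F4 | step 10 | (2S)-2-[4-(benzyloxy)-3,5-dimethoxyphenyl]-2-[(tert-butyldimethylsilyl)oxy]-N-methoxy-N-methylacetamide | CON(C)C(=O)[C@@H](O[Si](C)(C)C(C)(C)C)c1cc(OC)c(OCc2ccccc2)c(OC)c1
F5 | step 10 | (1S)-1-[4-(benzyloxy)-3,5-dimethoxyphenyl]-1-[(tert-butyldimethylsilyl)oxy]propan-2-one | CC(=O)[C@@H](O[Si](C)(C)C(C)(C)C)c1cc(OC)c(OCc2ccccc2)c(OC)c1
F6 | step 10 | (3S)-3-[4-(benzyloxy)-3,5-dimethoxyphenyl]-3-[(tert-butyldimethylsilyl)oxy]prop-1-en-2-yl trifluoromethanesulfonate | C=C(OS(=O)(=O)C(F)(F)F)[C@@H](O[Si](C)(C)C(C)(C)C)c1cc(OC)c(OCc2ccccc2)c(OC)c1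
F7 | step 9 | [4-(benzyloxy)-3,5-dimethoxyphenyl](oxo)acetic acid | OC(=O)C(=O)c1cc(OC)c(OCc2ccccc2)c(OC)c1
F8 | step 9 | 4-{[(4S)-2,2-dimethyl-1,3-dioxolan-4-yl]methyl}-2,6-dimethoxyphenyl [4-(benzyloxy)-3,5-dimethoxyphenyl](oxo)acetate | COc1cc(C[C@H]2COC(C)(C)O2)cc(OC)c1OC(=O)C(=O)c1cc(OC)c(OCc2ccccc2)c(OC)c1
F9 | step 9 | 4-{[(4S)-2,2-dimethyl-1,3-dioxolan-4-yl]methyl}-2,6-dimethoxyphenyl (2S)-[4-(benzyloxy)-3,5-dimethoxyphenyl](hydroxy)acetate | COc1cc(C[C@H]2COC(C)(C)O2)cc(OC)c1OC(=O)[C@@H](O)c1cc(OC)c(OCc2ccccc2)c(OC)c1
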